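**Remarks on the chemistry (assumptions)**
- Atoms carry germacrane numbers throughout: C1–C10 ring, C11–C13 lactone carbons, C14 methyl on C10, C15 methyl on C4; O6, O8, O9, O10 are the oxygens on those carbons.
- The acyloxy chain is a 4-hydroxy-3-methylbutanoate (four-carbon acid chain plus methyl), so it is taken from (R)-β-methyl-γ-butyrolactone and not from a glutarate.
- Compound 3 is expected as a mixture of alkene isomers and compound 10 as an anomeric mixture; both converge in the next step. The C10 carbinol configuration of 14 is inconsequential (oxidised in step 14).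

## The problem

Compound 39 is a cis-fused 6,12-germacranolide. A cyclodeca-1(10),4-diene (Z at C1=C10, E at C4=C5) carries an α-methylene-γ-lactone closed from C7 through C11/C12 to O6, an acyloxy group on C8 and a free hydroxyl on C9. The four contiguous ring stereocentres C6–C9 hold O6, C11, O8 and O9 on one face; a fifth, remote centre sits in the ester chain and must be brought in separately. The ring centres can be taken together from one hexose, but none of them can be trusted to fix the geometry of two trisubstituted alkenes in a medium ring, so the geometry has to come from a stereospecific step. Sensitive elements are: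
- the 1,5-diene (acid-induced transannular cyclisation, Cope equilibration);
- the α-methylene lactone (Michael acceptor, so it is introduced late);
- the cis-8,9-diol monoester (acyl migration under base);
- the pair O6/O8, which are equidistant from C12 and must be told apart for lactonisation.

The enabling feature is that C10=C1–C2–C3–C4=C5 is a 1,5-diene. Cutting C2–C3 and joining C5–C10 in the retro-Cope sense gives a cyclohexane C5–C10 with a vinyl carbinol at C10 and an isopropenyl group at C5. On that ring O6 and O8 are 1,3-cis, so a single acetal carbon can bridge them and freeze one chair. The task is thus to make a hexasubstituted cyclohexane with defined stereocentres, to differentiate four oxygens, and to release O6 selectively afterwards.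

## Retrosynthesis

**Ester and last protecting group.** Target 39 is cut at the O8–acyl bond and at a 2-naphthylmethyl ether on O9, giving 38 and then alcohol 31 plus acid 36. Acylating last keeps the two aliphatic esters away from every basic or reducing step. Keeping O9 masked until the end prevents acylation at the wrong oxygen and acyl migration. The forward reaction must esterify a hindered secondary alcohol beside a Michael acceptor (mixed-anhydride activation) and remove the naphthylmethyl group oxidatively under neutral conditions.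

**Lactone and methylene.** Alcohol 31 comes from 30 by oxidative removal of a 3,4-dimethoxybenzyl ether. Disconnecting C11=C13 (Mannich/elimination) gives lactone 26, and disconnecting the C12 carbonyl oxidation level gives diol 24. Diol 24 is traced to 23 and then to the O6/O8 arylidene acetal 22 by a reductive acetal opening. Methylenation by enolate chemistry is only possible before the ester chain is present, which fixes this order. The forward opening has to leave O6 free and O8 benzylated; this is the one regiochemical demand of the endgame.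

**C14 and the ten-membered ring.** The C10–C14 bond of 22 is cut to enol triflate 21. Triflate 21 is then taken back through the [3,3] shift (C2–C3 cut, C5–C10 joined) to the cis-1-vinyl-2-isopropenylcyclohexanol 18. Against a macrocyclisation, this transform removes the medium ring and both alkene geometries at once and creates no stereocentre. Carbinol 18 is far simpler than 21: a chair cyclohexane whose conformation is fixed by the acetal. The forward step must proceed through the chair with isopropenyl axial and vinyl equatorial and must deliver only the C1=C10 enolate.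

**Vinyl carbinol and lock.** Carbinol 18 is cut at C10–C1 to ketone 17. The acetal of 17 is cut to diol ketone 16, available from bis-silyl ether 15. Installing the acetal before the vinyl addition makes the ketone part of a 2,4-dioxabicyclo[3.3.1]nonane, whose endo face is shielded, so the nucleophile should enter from outside and place O10 axial as required.

**Cyclohexane ring.** Ketone 15 comes from alcohol 14. The C5–C10 bond of 14 is cut by a retro-carbonyl-ene reaction to the open-chain aldehyde 13, which carries a prenyl-type alkene. This cut removes the ring and creates the isopropenyl group and the C10 oxygen in one step. An aldol or allylation would need extra functional handles. The forward reaction must place isopropenyl trans to O6.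

**Chain from a hexose.** Aldehyde 13 (via 12) comes from triol 11 and this from lactol 10 by Wittig isopropylidenation. In 11 the substituents O6, C11, O8 and O9 lie on one side of the Fischer projection, the pattern of a 3-deoxy-3-C-branched D-allose. This is reached from diacetone-D-glucose 1 through ulose 2, alkylidene ester 3 and the hydrogenation product 4, followed by protecting-group adjustment (5–9). Four of the five ring stereocentres are bought or set on a rigid furanose, and O9 and C10–OH are differentiated while they are still a terminal diol.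

**Side chain.** Acid 36 is cut at its two ester bonds to benzyl ester 35 and hydroxy ester 34, and back to lactone 32, which already contains the stereocentre.

## Roads not taken

**Alternative 1: pinacol closure across C8–C9.** The cut is the C8–C9 bond of the cis-diol. Forward, a C8 aldehyde carbon and the C9 carbonyl carbon of a Z-enal on a preformed lactone chain would be coupled with TiCl3(DME)1.5 and Zn–Cu, or with SmI2, to give diol lactone A1.
- Merits: the lactone and both alkenes are made in an open chain, the ring and two stereocentres appear in one step, and the route would be clearly shorter than the chosen one. O6 is already distinguished because the lactone is in place.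
- Weak points: C8 and C9 would both be set during a ten-membered ring closure with no local control. The ketyl of a Z-enal is an allylic radical, so the C1=C10 geometry can be lost and coupling can occur at C1. The product is a free 8,9-diol, so acylation at O8 alone remains unsolved.
- Comparison: the chosen plan is longer but sets no stereocentre in the ring-forming step, fixes both geometries by a chair transition state, and carries O8 and O9 differentiated from the sugar stage.

**Alternative 2: photoadduct cycloreversion.** The cut runs the ring backwards into a bicyclo[2.2.0]hexane by re-forming the C1–C4 and C5–C10 σ bonds. Forward, an enone–alkene photocycloaddition would lay down C1–C10 and C4–C5, and flash thermolysis would then break C1–C4 and C5–C10 to give dienone A2.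
- Merits: very few steps to the ring, C14 and C15 are already in place (no triflate or iron step), and the C9 ketone is a handle for O9.
- Weak points: the six-membered enone would have to carry O6, the C7 chain and O8, so most of the cyclohexane work remains. Regio- and facial selectivity of the photocycloaddition are uncertain. The thermolysis runs at temperatures where cyclodeca-1,5-dienes equilibrate with divinylcyclohexanes. C9 would need a late reduction cis to O8.
- Comparison: this road is better in step count after ring formation. The chosen plan offers a low-temperature, anion-driven ring expansion and no late stereoselective reduction.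

**Alternative 3: nickel ynal macrocyclisation.** The cuts are C5–C6 and C4–C15. Forward, Ni(cod)2 with the carbene 1,3-dimesitylimidazol-2-ylidene would join a C6 aldehyde carbon to the terminal alkyne carbon C5 while Me2Zn delivers C15 to C4, giving allylic alcohol A3.
- Merits: the E-trisubstituted alkene, C15, the ring and a free O6 are formed together. O6 is therefore distinguished from O8 without any selective deprotection, which is a real advantage over step 20 of the chosen plan.
- Weak points: the C6 configuration (cis to the C7 chain) would be set in the macrocyclisation under remote control. The Z-alkene and the C7–C9 triad must be built in the linear chain. A ten-membered E-allylic ring closure competes with oligomerisation.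
- Comparison: overall length is similar. The chosen plan accepts one regioselective acetal opening in exchange for a ring-forming step that creates no stereocentre.

Key step: step 18

## Route

Step 1
Reactants: 1 1,2:5,6-di-O-isopropylidene-α-D-glucofuranose
Product: 2 1,2:5,6-di-O-isopropylidene-α-D-ribo-hexofuranos-3-ulose
Conditions: Dess–Martin periodinane, NaHCO3, CH2Cl2, 0 °C → rt
Reagents that add atoms: none
Why: Dess–Martin oxidation of the only free (secondary) hydroxyl; acetonides are inert under the buffered conditions.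

Step 2
Reactants: 2 1,2:5,6-di-O-isopropylidene-α-D-ribo-hexofuranos-3-ulose
Product: 3 ethyl (3-deoxy-1,2:5,6-di-O-isopropylidene-α-D-ribo-hexofuranos-3-ylidene)acetate (alkene isomers)
Conditions: (EtO)2P(O)CH2CO2Et, NaH, THF, 0 °C → rt
Reagents that add atoms: triethyl phosphonoacetate CCOC(=O)CP(=O)(OCC)OCC
Why: Horner–Wadsworth–Emmons olefination of the furanos-3-ulose, a standard entry to 3-C-branched sugars; both alkene isomers give the same product in step 3.

Step 3
Reactants: 3 ethyl (3-deoxy-1,2:5,6-di-O-isopropylidene-α-D-ribo-hexofuranos-3-ylidene)acetate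
Product: 4 3-deoxy-3-C-(2-ethoxy-2-oxoethyl)-1,2:5,6-di-O-isopropylidene-α-D-allofuranose
Conditions: H2 (1 atm), 10% Pd/C, EtOAc, rt
Reagents that add atoms: none
Why: Catalytic hydrogenation from the exo face of the cis-fused furanose–dioxolane puts H on the face opposite the 1,2-acetonide, so the branch (C11) ends cis to O2 (allo configuration); this sets C7.

Step 4
Reactants: 4 3-deoxy-3-C-(2-ethoxy-2-oxoethyl)-1,2:5,6-di-O-isopropylidene-α-D-allofuranose
Product: 5 3-deoxy-3-C-(2-hydroxyethyl)-1,2:5,6-di-O-isopropylidene-α-D-allofuranose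
Conditions: LiAlH4, THF, 0 °C
Reagents that add atoms: none
Why: Hydride reduction of the ester to the primary alcohol C12–OH; acetals are unaffected.

Step 5
Reactants: 5 3-deoxy-3-C-(2-hydroxyethyl)-1,2:5,6-di-O-isopropylidene-α-D-allofuranose
Product: 6 3-C-[2-(tert-butyldiphenylsilyloxy)ethyl]-3-deoxy-1,2:5,6-di-O-isopropylidene-α-D-allofuranose
Conditions: t-BuPh2SiCl, imidazole, DMF, rt
Reagents that add atoms: tert-butyl(chloro)diphenylsilane CC(C)(C)[Si](Cl)(c1ccccc1)c1ccccc1
Why: Silylation of the primary alcohol; this silyl ether tolerates the aqueous acid, base, Lewis acid and hydride steps that follow and is removed by fluoride in step 21.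

Step 6
Reactants: 6 3-C-[2-(tert-butyldiphenylsilyloxy)ethyl]-3-deoxy-1,2:5,6-di-O-isopropylidene-α-D-allofuranose
Product: 7 3-C-[2-(tert-butyldiphenylsilyloxy)ethyl]-3-deoxy-1,2-O-isopropylidene-α-D-allofuranose
Conditions: AcOH/H2O (7:3), rt
Reagents that add atoms: none
Why: Selective hydrolysis of the terminal 5,6-acetonide, which is much more labile than the ring-fused 1,2-acetonide.

Step 7
Reactants: 7 3-C-[2-(tert-butyldiphenylsilyloxy)ethyl]-3-deoxy-1,2-O-isopropylidene-α-D-allofuranose
Product: 8 3-C-[2-(tert-butyldiphenylsilyloxy)ethyl]-3-deoxy-1,2-O-isopropylidene-6-O-trityl-α-D-allofuranose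
Conditions: Ph3CCl, pyridine, DMAP (cat.), CH2Cl2, rt
Reagents that add atoms: trityl chloride ClC(c1ccccc1)(c1ccccc1)c1ccccc1
Why: Tritylation is selective for the primary hydroxyl of the 5,6-diol.

Step 8
Reactants: 8 3-C-[2-(tert-butyldiphenylsilyloxy)ethyl]-3-deoxy-1,2-O-isopropylidene-6-O-trityl-α-D-allofuranose
Product: 9 3-C-[2-(tert-butyldiphenylsilyloxy)ethyl]-3-deoxy-1,2-O-isopropylidene-5-O-(2-naphthylmethyl)-6-O-trityl-α-D-allofuranose
Conditions: NaH, 2-(bromomethyl)naphthalene, Bu4NI (cat.), DMF, 0 °C → rt
Reagents that add atoms: 2-(bromomethyl)naphthalene BrCc1ccc2ccccc2c1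
Why: Williamson etherification of the remaining secondary hydroxyl (the future O9); the naphthylmethyl ether is acid- and base-stable and is cleaved oxidatively at the end.

Step 9
Reactants: 9 3-C-[2-(tert-butyldiphenylsilyloxy)ethyl]-3-deoxy-1,2-O-isopropylidene-5-O-(2-naphthylmethyl)-6-O-trityl-α-D-allofuranose
Product: 10 3-C-[2-(tert-butyldiphenylsilyloxy)ethyl]-3-deoxy-5-O-(2-naphthylmethyl)-D-allofuranose (anomeric mixture)
Conditions: CF3CO2H/H2O (4:1), 0 °C → rt
Reagents that add atoms: none
Why: Aqueous acid removes the trityl ether and the 1,2-acetonide in one operation and exposes the lactol; the primary tert-butyldiphenylsilyl ether and the naphthylmethyl ether are stable to this medium.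

Step 10
Reactants: 10 3-C-[2-(tert-butyldiphenylsilyloxy)ethyl]-3-deoxy-5-O-(2-naphthylmethyl)-D-allofuranose
Product: 11 open-chain triol: C10H2OH, C9–O-naphthylmethyl, C8–OH, C7–CH2CH2OSi(t-Bu)Ph2, C6–OH, C5H=C4(CH3)2
Conditions: i-PrPPh3+ I−, n-BuLi (excess ylide), THF, −78 °C → rt
Reagents that add atoms: isopropyltriphenylphosphonium iodide CC(C)[P+](c1ccccc1)(c1ccccc1)c1ccccc1.[I-]
Why: Wittig olefination of the lactol through its open hydroxy-aldehyde form with a non-stabilised ylide gives the prenyl-type alkene; the α-oxygen is present as alkoxide, which protects C6 from epimerisation.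

Step 11
Reactants: 11 open-chain triol
Product: 12 tris(triethylsilyl) ether of 11 (O6, O8 and the C10 primary oxygen silylated)
Conditions: Et3SiOTf, 2,6-lutidine, CH2Cl2, −78 → 0 °C
Reagents that add atoms: triethylsilyl trifluoromethanesulfonate CC[Si](CC)(CC)OS(=O)(=O)C(F)(F)F
Why: Exhaustive silylation of one primary and two secondary hydroxyls; the three groups are chosen so that the primary one can be oxidised directly in step 12.

Step 12
Reactants: 12 tris(triethylsilyl) ether
Product: 13 aldehyde: C10HO, C9–O-naphthylmethyl, C8–OSiEt3, C7–CH2CH2OSi(t-Bu)Ph2, C6–OSiEt3, C5H=C4(CH3)2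
Conditions: (COCl)2, DMSO, CH2Cl2, −78 → −30 °C; then Et3N, −78 → 0 °C
Reagents that add atoms: none
Why: Swern conditions cleave and oxidise primary triethylsilyl ethers directly while secondary triethylsilyl and tert-butyldiphenylsilyl ethers survive; low-temperature amine treatment keeps the α-alkoxy centre C9 intact.

Step 13
Reactants: 13 aldehyde
Product: 14 cyclohexanol: ring C5–C10, C5 isopropenyl trans to O6; O6-SiEt3, C7 chain, O8-SiEt3, O9-naphthylmethyl and C10–OH on the opposite face
Conditions: Me2AlCl, CH2Cl2, −78 °C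
Reagents that add atoms: none
Why: Intramolecular carbonyl-ene reaction of a δ,ε-unsaturated aldehyde with a trisubstituted alkene (the citronellal-to-isopulegol reaction) forms C5–C10 and the isopropenyl group. In the closed chair-like transition state C4 is equatorial and H6 eclipses the alkene to avoid A(1,3) strain with the cis methyl, so O6 is equatorial and isopropenyl ends trans to O6 (sets C5). Chelation of aluminium by the aldehyde and O9 favours the C10 epimer shown, which is of no consequence.

Step 14
Reactants: 14 cyclohexanol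
Product: 15 cyclohexanone: C10 ketone, C5 isopropenyl, O6-SiEt3, O8-SiEt3, O9-naphthylmethyl
Conditions: Dess–Martin periodinane, NaHCO3, CH2Cl2, 0 °C
Reagents that add atoms: none
Why: Buffered Dess–Martin oxidation of the secondary alcohol avoids enolisation of the β,γ-unsaturated, α-alkoxy ketone.

Step 15
Reactants: 15 cyclohexanone
Product: 16 diol ketone: O6–H and O8–H free
Conditions: HF·pyridine, pyridine, THF, 0 °C
Reagents that add atoms: none
Why: Buffered fluoride removes the two secondary triethylsilyl ethers much faster than the primary tert-butyldiphenylsilyl ether, under conditions too mild for β-elimination of the β-hydroxy ketone.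

Step 16
Reactants: 16 diol ketone
Product: 17 bicyclic acetal ketone: O6 and O8 bridged by CH(3,4-dimethoxyphenyl), aryl exo; 2,4-dioxabicyclo[3.3.1]nonan-7-one core
Conditions: 3,4-(MeO)2C6H3CH(OMe)2, PPTS (cat.), 4 Å molecular sieves, CH2Cl2, rt
Reagents that add atoms: 3,4-dimethoxybenzaldehyde dimethyl acetal COC(OC)c1ccc(OC)c(OC)c1
Why: Acid-catalysed transacetalisation of a cis-1,3-cyclohexanediol gives the bridged 1,3-dioxane under thermodynamic control, with hydrogen inside and aryl outside; it fixes the chair with O6/O8 axial, isopropenyl axial and the C7 chain and O9 equatorial.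

Step 17
Reactants: 17 bicyclic acetal ketone
Product: 18 cis-1-vinyl-2-isopropenylcyclohexanol: C10 bears axial OH (cis to O6, O8, O9) and equatorial vinyl (cis to isopropenyl)
Conditions: CH2=CHMgBr, CeCl3, THF, −78 °C
Reagents that add atoms: vinylmagnesium bromide C=C[Mg]Br
Why: Organocerium 1,2-addition suppresses enolisation and β-alkoxide loss. The nucleophile attacks the bicyclo[3.3.1] ketone from the exo face, away from the dioxane bridge, so O10 becomes endo/axial (sets C10).

Step 18
Reactants: 18 cis-1-vinyl-2-isopropenylcyclohexanol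
Product: 21 ten-membered 1(10),4-dienyl C10 trifluoromethanesulfonate (O6/O8 acetal, O9-naphthylmethyl, C12-OSi(t-Bu)Ph2), via potassium C10 alkoxide 19 (not isolated), via ten-membered potassium enolate 20 (not isolated)
Conditions: KN(SiMe3)2, 18-crown-6, THF, −78 → 0 °C; then PhNTf2, −78 → 0 °C
Reagents that add atoms: N-phenylbis(trifluoromethanesulfonimide) O=S(=O)(N(c1ccccc1)S(=O)(=O)C(F)(F)F)C(F)(F)F
Why: The base and crown ether give the dissociated potassium alkoxide 19, which accelerates the [3,3] shift of the 3-oxido-1,5-diene C2=C1–C10–C5–C4=C3. C2 bonds to C3 while C5–C10 breaks, so the ten-membered ring arises by four-carbon ring expansion and not by an end-to-end cyclisation, and formation of enolate 20 makes it irreversible. The closest known reaction type is the anionic oxy-Cope ring expansion of 1,2-dialkenylcyclohexanols to cyclodec-5-enones with O-sulfonylation of the enolate. No stereocentre is formed; C5 and C10 become trigonal. The step needs Z at C1=C10 and E at C4=C5: the acetal holds the chair with isopropenyl axial and vinyl equatorial, so in the chair transition state C9 is pseudo-axial (cis to C2), C6 and the oxido group pseudo-equatorial (C6 trans to C3). The enolate is generated only as C1=C10–O and is trapped by PhNTf2 at low temperature before proton transfer toward C9 can occur. The axial C6–O and C8–O bonds are gauche to the C5–C10 and C9–C10 bonds, so Grob-type fragmentation of 19 has no aligned pathway.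

Step 19
Reactants: 21 ten-membered 1(10),4-dienyl C10 trifluoromethanesulfonate
Product: 22 ten-membered (1(10)Z,4E)-diene with C14 methyl on C10 (O6/O8 acetal, O9-naphthylmethyl, C12-OSi(t-Bu)Ph2)
Conditions: MeMgBr, Fe(acac)3 (cat.), THF/NMP, −30 → 0 °C
Reagents that add atoms: methylmagnesium bromide C[Mg]Br
Why: Iron-catalysed cross-coupling of an alkenyl triflate with a methyl Grignard reagent proceeds with retention of alkene geometry at low temperature and tolerates acetals and silyl ethers.

Step 20
Reactants: 22 ten-membered diene acetal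
Product: 23 O6–H alcohol with O8-(3,4-dimethoxybenzyl), O9-naphthylmethyl, C12-OSi(t-Bu)Ph2
Conditions: i-Bu2AlH, CH2Cl2, −78 → 0 °C; aqueous KNaC4H4O6 work-up
Reagents that add atoms: none
Why: Reductive opening of an arylidene acetal by an aluminium hydride: aluminium binds the less encumbered oxygen, which becomes the free hydroxyl. O6 is flanked by the trigonal C5, whereas O8 lies between C7 and the naphthylmethoxy-bearing C9, so the benzyl group should remain on O8.

Step 21
Reactants: 23 O6–H alcohol
Product: 24 6,12-diol (O8-(3,4-dimethoxybenzyl), O9-naphthylmethyl)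
Conditions: Bu4NF, THF, 0 °C → rt
Reagents that add atoms: none
Why: Fluoride cleavage of the primary silyl ether; no base-sensitive group is present at this stage.

Step 22
Reactants: 24 6,12-diol
Product: 26 cis-fused 6,12-γ-lactone (C11 still CH2), via lactol 25 (not isolated)
Conditions: TEMPO (cat.), PhI(OAc)2, CH2Cl2, rt
Reagents that add atoms: none
Why: Oxoammonium oxidation is selective for the primary alcohol; the aldehyde closes onto O6–H to the five-membered lactol, which is oxidised on to the lactone (oxidative lactonisation of a 1,4-diol).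

Step 23
Reactants: 26 cis-fused 6,12-γ-lactone
Product: 30 α-methylene lactone (O8-(3,4-dimethoxybenzyl), O9-naphthylmethyl), via lithium enolate 27 (not isolated), via Mannich base 28 (not isolated), via trimethylammonium iodide 29 (not isolated)
Conditions: LiN(i-Pr)2, THF, −78 °C; CH2=NMe2+ I−, −78 °C → rt; then MeI, MeOH, rt; then aqueous NaHCO3, CH2Cl2, rt
Reagents that add atoms: dimethylmethyleneammonium iodide (Eschenmoser's salt) C=[N+](C)C.[I-]
Why: Mannich aminomethylation of the lactone enolate, N-methylation and β-elimination is the standard α-methylenation of γ-lactones; C11 is the only acidic position and both remaining hydroxyls are masked as ethers.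

Step 24
Reactants: 30 α-methylene lactone
Product: 31 8-hydroxy α-methylene lactone (O9-naphthylmethyl)
Conditions: DDQ, CH2Cl2/pH 7 phosphate buffer, 0 °C
Reagents that add atoms: none
Why: Oxidative debenzylation; the 3,4-dimethoxybenzyl ether is oxidised much faster than a 2-naphthylmethyl ether, so O8 alone is released under neutral conditions.

Step 25
Reactants: 32 (R)-4-methyldihydrofuran-2(3H)-one
Product: 34 benzyl (R)-4-hydroxy-3-methylbutanoate, via potassium carboxylate 33 (not isolated)
Conditions: KOH, MeOH/H2O, rt; evaporate; then BnBr, Bu4NI (cat.), DMF, rt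
Reagents that add atoms: potassium hydroxide [K+].[OH-]; benzyl bromide BrCc1ccccc1
Why: Saponification of the lactone and O-alkylation of the carboxylate salt give the γ-hydroxy ester without touching the stereocentre; it is acylated at once to prevent relactonisation.

Step 26
Reactants: 34 benzyl (R)-4-hydroxy-3-methylbutanoate
Product: 35 benzyl (R)-3-methyl-4-(octadecanoyloxy)butanoate
Conditions: C17H35COCl, pyridine, DMAP (cat.), CH2Cl2, 0 °C → rt
Reagents that add atoms: octadecanoyl chloride CCCCCCCCCCCCCCCCCC(=O)Cl
Why: Acylation of a primary alcohol with an acid chloride.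

Step 27
Reactants: 35 benzyl (R)-3-methyl-4-(octadecanoyloxy)butanoate
Product: 36 (R)-3-methyl-4-(octadecanoyloxy)butanoic acid
Conditions: H2 (1 atm), 10% Pd/C, EtOAc, rt
Reagents that add atoms: none
Why: Hydrogenolysis of the benzyl ester leaves the alkyl ester untouched.

Step 28
Reactants: 31 8-hydroxy α-methylene lactone; 36 (R)-3-methyl-4-(octadecanoyloxy)butanoic acid
Product: 38 O9-(2-naphthylmethyl) ether of the target, via mixed anhydride 37 (not isolated)
Conditions: 36, 2,4,6-Cl3C6H2COCl, Et3N, THF, rt; then 31, DMAP, toluene, rt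
Reagents that add atoms: none
Why: Yamaguchi esterification acylates hindered secondary alcohols under mild conditions; the acid has no α-stereocentre, and the methylene lactone tolerates DMAP at room temperature.

Step 29
Reactants: 38 O9-(2-naphthylmethyl) ether of the target
Product: 39 CNP0114940.1
Conditions: DDQ, CH2Cl2/pH 7 phosphate buffer, rt
Reagents that add atoms: none
Why: Oxidative cleavage of the allylic 2-naphthylmethyl ether under neutral conditions avoids acid-induced transannular cyclisation and base-induced O8→O9 acyl migration.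

## Compound list

1 | 1,2:5,6-di-O-isopropylidene-α-D-glucofuranose | CC1(C)O[C@H]2[C@@H](O1)O[C@@H]([C@@H]2O)[C@H]3COC(C)(C)O3 | starting material
2 | 1,2:5,6-di-O-isopropylidene-α-D-ribo-hexofuranos-3-ulose | CC1(C)O[C@H]2[C@@H](O1)O[C@@H](C2=O)[C@H]3COC(C)(C)O3 | intermediate
3 | ethyl (3-deoxy-1,2:5,6-di-O-isopropylidene-α-D-ribo-hexofuranos-3-ylidene)acetate, alkene isomers (geometry left open) | CC1(C)O[C@H]2[C@@H](O1)O[C@@H](C2=CC(=O)OCC)[C@H]3COC(C)(C)O3 | intermediate
4 | 3-deoxy-3-C-(2-ethoxy-2-oxoethyl)-1,2:5,6-di-O-isopropylidene-α-D-allofuranose | CC1(C)O[C@H]2[C@@H](O1)O[C@@H]([C@H]2CC(=O)OCC)[C@H]3COC(C)(C)O3 | intermediate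
5 | 3-deoxy-3-C-(2-hydroxyethyl)-1,2:5,6-di-O-isopropylidene-α-D-allofuranose | CC1(C)O[C@H]2[C@@H](O1)O[C@@H]([C@H]2CCO)[C@H]3COC(C)(C)O3 | intermediate
6 | 3-C-[2-(tert-butyldiphenylsilyloxy)ethyl]-3-deoxy-1,2:5,6-di-O-isopropylidene-α-D-allofuranose | CC1(C)O[C@H]2[C@@H](O1)O[C@@H]([C@H]2CCO[Si](c3ccccc3)(c4ccccc4)C(C)(C)C)[C@H]5COC(C)(C)O5 | intermediate
7 | 3-C-[2-(tert-butyldiphenylsilyloxy)ethyl]-3-deoxy-1,2-O-isopropylidene-α-D-allofuranose | CC1(C)O[C@H]2[C@@H](O1)O[C@@H]([C@H]2CCO[Si](c3ccccc3)(c4ccccc4)C(C)(C)C)[C@H](O)CO | intermediate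
8 | 6-O-trityl derivative of 7 | CC1(C)O[C@H]2[C@@H](O1)O[C@@H]([C@H]2CCO[Si](c3ccccc3)(c4ccccc4)C(C)(C)C)[C@H](O)COC(c5ccccc5)(c6ccccc6)c7ccccc7 | intermediate
9 | 5-O-(2-naphthylmethyl)-6-O-trityl derivative of 7 | CC1(C)O[C@H]2[C@@H](O1)O[C@@H]([C@H]2CCO[Si](c3ccccc3)(c4ccccc4)C(C)(C)C)[C@H](OCc5ccc6ccccc6c5)COC(c7ccccc7)(c8ccccc8)c9ccccc9 | intermediate
10 | 3-C-[2-(tert-butyldiphenylsilyloxy)ethyl]-3-deoxy-5-O-(2-naphthylmethyl)-D-allofuranose (anomeric mixture) | OC1[C@H](O)[C@H](CCO[Si](c2ccccc2)(c3ccccc3)C(C)(C)C)[C@H](O1)[C@H](OCc4ccc5ccccc5c4)CO | intermediate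
11 | open-chain triol (C10H2OH, C9–O-naphthylmethyl, C8–OH, C7–CH2CH2OSi(t-Bu)Ph2, C6–OH, C5H=C4Me2; C6–C9 as in 3-deoxy-D-allose) | CC(C)=C[C@H](O)[C@H](CCO[Si](c1ccccc1)(c2ccccc2)C(C)(C)C)[C@H](O)[C@H](OCc3ccc4ccccc4c3)CO | intermediate
12 | tris(triethylsilyl) ether of 11 | CC(C)=C[C@H](O[Si](CC)(CC)CC)[C@H](CCO[Si](c1ccccc1)(c2ccccc2)C(C)(C)C)[C@H](O[Si](CC)(CC)CC)[C@H](OCc3ccc4ccccc4c3)CO[Si](CC)(CC)CC | intermediate
13 | C10 aldehyde with O6- and O8-triethylsilyl ethers | CC(C)=C[C@H](O[Si](CC)(CC)CC)[C@H](CCO[Si](c1ccccc1)(c2ccccc2)C(C)(C)C)[C@H](O[Si](CC)(CC)CC)[C@H](OCc3ccc4ccccc4c3)C=O | intermediate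
14 | 2-isopropenylcyclohexanol (ring C5–C10; isopropenyl trans to O6; O6, C11, O8, O9, O10 on the other face) | C=C(C)[C@H]1[C@H](O[Si](CC)(CC)CC)[C@H](CCO[Si](c2ccccc2)(c3ccccc3)C(C)(C)C)[C@H](O[Si](CC)(CC)CC)[C@H](OCc4ccc5ccccc5c4)[C@@H]1O | intermediate
15 | 2-isopropenylcyclohexanone (C10 ketone; O6, O8 triethylsilyl) | C=C(C)[C@H]1[C@H](O[Si](CC)(CC)CC)[C@H](CCO[Si](c2ccccc2)(c3ccccc3)C(C)(C)C)[C@H](O[Si](CC)(CC)CC)[C@H](OCc4ccc5ccccc5c4)C1=O | intermediate
16 | 6,8-diol ketone | C=C(C)[C@H]1[C@H](O)[C@H](CCO[Si](c2ccccc2)(c3ccccc3)C(C)(C)C)[C@H](O)[C@H](OCc4ccc5ccccc5c4)C1=O | intermediate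
17 | O6/O8 (3,4-dimethoxybenzylidene) acetal ketone, aryl exo | C=C(C)[C@H]1[C@@H]2O[C@@H](c3ccc(OC)c(OC)c3)O[C@@H]([C@H]2CCO[Si](c4ccccc4)(c5ccccc5)C(C)(C)C)[C@H](OCc6ccc7ccccc7c6)C1=O | intermediate
18 | acetal-locked cis-1-vinyl-2-isopropenylcyclohexanol (O10 axial, cis to O6/O8/O9) | C=C(C)[C@H]1[C@@H]2O[C@@H](c3ccc(OC)c(OC)c3)O[C@@H]([C@H]2CCO[Si](c4ccccc4)(c5ccccc5)C(C)(C)C)[C@H](OCc6ccc7ccccc7c6)[C@@]1(O)C=C | intermediate
19 | potassium C10 alkoxide of 18 | C=C(C)[C@H]1[C@@H]2O[C@@H](c3ccc(OC)c(OC)c3)O[C@@H]([C@H]2CCO[Si](c4ccccc4)(c5ccccc5)C(C)(C)C)[C@H](OCc6ccc7ccccc7c6)[C@@]1([O-])C=C.[K+] | intermediate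
20 | ten-membered potassium enolate (C1=C10–O) | [K+].[O-]/C1=C/CC/C(C)=C/[C@@H]2O[C@@H](c3ccc(OC)c(OC)c3)O[C@H]([C@@H]1OCc4ccc5ccccc5c4)[C@H]2CCO[Si](c6ccccc6)(c7ccccc7)C(C)(C)C | intermediate
21 | ten-membered 1(10),4-dienyl C10 triflate (C9 cis to C2; C4=C5 E) | O=S(=O)(O/C1=C/CC/C(C)=C/[C@@H]2O[C@@H](c3ccc(OC)c(OC)c3)O[C@H]([C@@H]1OCc4ccc5ccccc5c4)[C@H]2CCO[Si](c6ccccc6)(c7ccccc7)C(C)(C)C)C(F)(F)F | intermediate
22 | (1(10)Z,4E)-germacradiene acetal with C14 methyl | C/C1=C/CC/C(C)=C/[C@@H]2O[C@@H](c3ccc(OC)c(OC)c3)O[C@H]([C@@H]1OCc4ccc5ccccc5c4)[C@H]2CCO[Si](c6ccccc6)(c7ccccc7)C(C)(C)C | intermediate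
23 | 6-hydroxy-8-O-(3,4-dimethoxybenzyl)-9-O-(2-naphthylmethyl)-12-O-silyl germacradiene | C/C1=C/CC/C(C)=C/[C@H](O)[C@H](CCO[Si](c2ccccc2)(c3ccccc3)C(C)(C)C)[C@H](OCc4ccc(OC)c(OC)c4)[C@@H]1OCc5ccc6ccccc6c5 | intermediate
24 | 6,12-diol | C/C1=C/CC/C(C)=C/[C@H](O)[C@H](CCO)[C@H](OCc2ccc(OC)c(OC)c2)[C@@H]1OCc3ccc4ccccc4c3 | intermediate
25 | 6,12-lactol (epimers at C12) | C1C(O)O[C@H]2/C=C(\C)CC/C=C(/C)[C@@H](OCc3ccc4ccccc4c3)[C@@H](OCc5ccc(OC)c(OC)c5)[C@@H]12 | intermediate
26 | cis-fused 6,12-γ-lactone (11,13-dihydro, C11 = CH2) | C1C(=O)O[C@H]2/C=C(\C)CC/C=C(/C)[C@@H](OCc3ccc4ccccc4c3)[C@@H](OCc5ccc(OC)c(OC)c5)[C@@H]12 | intermediate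
27 | lithium enolate of 26 | C1=C([O-])O[C@H]2/C=C(\C)CC/C=C(/C)[C@@H](OCc3ccc4ccccc4c3)[C@@H](OCc5ccc(OC)c(OC)c5)[C@@H]12.[Li+] | intermediate
28 | C11-(dimethylaminomethyl) lactone (Mannich base, C11 epimers) | CN(C)CC1C(=O)O[C@H]2/C=C(\C)CC/C=C(/C)[C@@H](OCc3ccc4ccccc4c3)[C@@H](OCc5ccc(OC)c(OC)c5)[C@@H]12 | intermediate
29 | trimethylammonium iodide of 28 | C[N+](C)(C)CC1C(=O)O[C@H]2/C=C(\C)CC/C=C(/C)[C@@H](OCc3ccc4ccccc4c3)[C@@H](OCc5ccc(OC)c(OC)c5)[C@@H]12.[I-] | intermediate
30 | α-methylene lactone, O8-(3,4-dimethoxybenzyl), O9-(2-naphthylmethyl) | C=C1C(=O)O[C@H]2/C=C(\C)CC/C=C(/C)[C@@H](OCc3ccc4ccccc4c3)[C@@H](OCc5ccc(OC)c(OC)c5)[C@@H]12 | intermediate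
31 | 8-hydroxy α-methylene lactone, O9-(2-naphthylmethyl) | C=C1C(=O)O[C@H]2/C=C(\C)CC/C=C(/C)[C@@H](OCc3ccc4ccccc4c3)[C@@H](O)[C@@H]12 | intermediate
32 | (R)-4-methyldihydrofuran-2(3H)-one | C[C@H]1COC(=O)C1 | starting material
33 | potassium (R)-4-hydroxy-3-methylbutanoate | C[C@@H](CO)CC(=O)[O-].[K+] | intermediate
34 | benzyl (R)-4-hydroxy-3-methylbutanoate | C[C@@H](CO)CC(=O)OCc1ccccc1 | intermediate
35 | benzyl (R)-3-methyl-4-(octadecanoyloxy)butanoate | C[C@@H](COC(=O)CCCCCCCCCCCCCCCCC)CC(=O)OCc1ccccc1 | intermediate
36 | (R)-3-methyl-4-(octadecanoyloxy)butanoic acid | C[C@@H](COC(=O)CCCCCCCCCCCCCCCCC)CC(=O)O | intermediate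
37 | mixed anhydride of 36 with 2,4,6-trichlorobenzoic acid | C[C@@H](COC(=O)CCCCCCCCCCCCCCCCC)CC(=O)OC(=O)c1c(Cl)cc(Cl)cc1Cl | intermediate
38 | O9-(2-naphthylmethyl) ether of the target | C=C1C(=O)O[C@H]2/C=C(\C)CC/C=C(/C)[C@@H](OCc3ccc4ccccc4c3)[C@@H](OC(=O)C[C@@H](C)COC(=O)CCCCCCCCCCCCCCCCC)[C@@H]12 | intermediate
39 | CNP0114940.1 | C=C1C(=O)O[C@H]2/C=C(\C)CC/C=C(/C)[C@@H](O)[C@@H](OC(=O)C[C@@H](C)COC(=O)CCCCCCCCCCCCCCCCC)[C@@H]12 | target

## Step count and least certain steps

Total: 29 steps. Longest linear sequence: 26 steps (steps 1–24, 28, 29); the side chain takes 3 steps (25–27).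

**Step 18 (key step).** The [3,3] shift could pass in part through a boat-like arrangement, which would scramble the alkene geometry. The dissociated alkoxide or enolate could also undergo proton transfer toward C9 followed by loss of the C8 oxygen before the triflating agent reacts. Fallback, same disconnection without an anion: from 18, silylation (N-trimethylsilylimidazole) gives the trimethylsilyl ether F1. Thermal siloxy-Cope rearrangement in a sealed, base-washed vessel (decalin, about 200 °C) gives the ten-membered trimethylsilyl enol ether F2, in which the enolate regiochemistry is stored covalently. Cleavage with MeLi at −78 °C gives the lithium enolate F3, which is trapped with PhNTf2 to rejoin the route at 21.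

**Step 13.** The Lewis acid may ionise the allylic C6 silyl ether, or the ring may close through the chair with O6 axial, giving poor facial selectivity at C5. Fallback, ring closure by allylmetal addition instead of the ene reaction: from 12, SeO2 (cat.)/t-BuOOH oxidises the E-methyl group to the allylic alcohol F4. MsCl/Et3N/LiCl gives the allylic chloride F5, and the Swern conditions of step 12 give the chloro aldehyde F6. CrCl2 in THF (Nozaki–Hiyama allylation through the γ-carbon C5 in a closed chair) forms C5–C10 with the isopropenyl group and returns to 14.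

**Step 20.** Coordination of aluminium to O8, assisted by the neighbouring ether oxygen on C9, would reverse the regiochemistry of the opening and leave the benzyl group on O6. Fallback, stepwise differentiation instead of regioselective hydride opening: from 22, mild hydrolysis (80% AcOH, rt) gives the 6,8-diol F7. Silylation of the less hindered allylic O6–H (t-BuMe2SiCl, imidazole) gives the O6 silyl ether F8. 3,4-Dimethoxybenzyl trichloroacetimidate with La(OTf)3 (cat.) gives the fully protected ether F9. Bu4NF then removes both silyl groups and returns to 24.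

**Step 17.** The vinyl nucleophile may act as a base; enolisation toward C5 or C9 would lead to epimerisation at C5 or to β-elimination of an acetal oxygen. Fallback with a smaller, less basic two-carbon nucleophile: from 17, HC≡CMgBr/CeCl3 at −78 °C gives the ethynyl carbinol F10. Semihydrogenation (H2, Pd/CaCO3 poisoned with Pb(OAc)2, quinoline) reduces the alkyne only and returns to 18.

## Further compounds

F1 | step 18 | trimethylsilyl ether of 18 | C=C(C)[C@H]1[C@@H]2O[C@@H](c3ccc(OC)c(OC)c3)O[C@@H]([C@H]2CCO[Si](c4ccccc4)(c5ccccc5)C(C)(C)C)[C@H](OCc6ccc7ccccc7c6)[C@@]1(O[Si](C)(C)C)C=C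
F2 | step 18 | ten-membered trimethylsilyl enol ether | C[Si](C)(C)O/C1=C/CC/C(C)=C/[C@@H]2O[C@@H](c3ccc(OC)c(OC)c3)O[C@H]([C@@H]1OCc4ccc5ccccc5c4)[C@H]2CCO[Si](c6ccccc6)(c7ccccc7)C(C)(C)C
F3 | step 18 | ten-membered lithium enolate | [Li+].[O-]/C1=C/CC/C(C)=C/[C@@H]2O[C@@H](c3ccc(OC)c(OC)c3)O[C@H]([C@@H]1OCc4ccc5ccccc5c4)[C@H]2CCO[Si](c6ccccc6)(c7ccccc7)C(C)(C)C
F4 | step 13 | (E)-allylic alcohol from 12 | OC/C(C)=C/[C@H](O[Si](CC)(CC)CC)[C@H](CCO[Si](c1ccccc1)(c2ccccc2)C(C)(C)C)[C@H](O[Si](CC)(CC)CC)[C@H](OCc3ccc4ccccc4c3)CO[Si](CC)(CC)CC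
F5 | step 13 | (E)-allylic chloride | ClC/C(C)=C/[C@H](O[Si](CC)(CC)CC)[C@H](CCO[Si](c1ccccc1)(c2ccccc2)C(C)(C)C)[C@H](O[Si](CC)(CC)CC)[C@H](OCc3ccc4ccccc4c3)CO[Si](CC)(CC)CC
F6 | step 13 | chloro aldehyde | ClC/C(C)=C/[C@H](O[Si](CC)(CC)CC)[C@H](CCO[Si](c1ccccc1)(c2ccccc2)C(C)(C)C)[C@H](O[Si](CC)(CC)CC)[C@H](OCc3ccc4ccccc4c3)C=O
F7 | step 20 | 6,8-diol of the germacradiene | C/C1=C/CC/C(C)=C/[C@H](O)[C@H](CCO[Si](c2ccccc2)(c3ccccc3)C(C)(C)C)[C@H](O)[C@@H]1OCc4ccc5ccccc5c4
F8 | step 20 | O6 tert-butyldimethylsilyl ether of the 6,8-diol | C/C1=C/CC/C(C)=C/[C@H](O[Si](C)(C)C(C)(C)C)[C@H](CCO[Si](c2ccccc2)(c3ccccc3)C(C)(C)C)[C@H](O)[C@@H]1OCc4ccc5ccccc5c4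
F9 | step 20 | O6 silyl, O8 3,4-dimethoxybenzyl ether | C/C1=C/CC/C(C)=C/[C@H](O[Si](C)(C)C(C)(C)C)[C@H](CCO[Si](c2ccccc2)(c3ccccc3)C(C)(C)C)[C@H](OCc4ccc(OC)c(OC)c4)[C@@H]1OCc5ccc6ccccc6c5
F10 | step 17 | ethynyl carbinol | C=C(C)[C@H]1[C@@H]2O[C@@H](c3ccc(OC)c(OC)c3)O[C@@H]([C@H]2CCO[Si](c4ccccc4)(c5ccccc5)C(C)(C)C)[C@H](OCc6ccc7ccccc7c6)[C@@]1(O)C#C
A1 | alternative 1 | ten-membered cis-8,9-diol lactone | O[C@@H]1/C(C)=C\CC/C(C)=C/[C@@H]2OC(=O)C[C@@H]2[C@@H]1O
A2 | alternative 2 | ten-membered Z,E-dienone with C9 ketone | O=C1/C(C)=C\CC/C(C)=C/[C@H](O[Si](CC)(CC)CC)[C@H](C2COC(C)(C)OC2)[C@@H]1O[Si](C)(C)C(C)(C)C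
A3 | alternative 3 | ten-membered E-allylic C6 alcohol with C12 methyl ester | O[C@H]1/C=C(\C)CC/C=C(/C)[C@@H](O[Si](C)(C)C(C)(C)C)[C@@H](OCc2ccc(OC)cc2)[C@H]1CC(=O)OC
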